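## Structural features

The target is a 1-aryltetralin cyclolignan: a tetrasubstituted benzene (ring A, methoxy at C6, hydroxyl at C7) is fused through C4a and C8a to a saturated six-membered carbocycle (ring B, C1 to C4), and a guaiacyl group (ring C) is attached at C1. C1, C2 and C3 are three contiguous stereocentres, (1S,2R,3R), with the aryl group, the C2 arm and the C3 arm mutually trans and all pseudo-equatorial. C2 and C3 each carry a one-carbon oxygenated arm (C2a and C3a); these two primary carbinols are chemically almost identical, yet only C2a bears the hydrogen sulfate. The fragile parts are the sulfate monoester (acid-labile, very polar, best introduced late and kept as a salt), the two free phenols (one of them para to the benzylic C1, hence prone to oxidation and quinone methide chemistry) and the doubly benzylic C1–H. The real difficulty is threefold: absolute control of the stereotriad, differentiation of C2a from C3a, and an end game that the sulfate survives. The key step exploits the fact that C1 is bonded to C8a of ring A, whose C6 methoxy group is para to C8a, and to ring C, whose oxygen is para to C1. C1 can therefore be ionised to a doubly donor-stabilised benzhydryl cation, and C2 can be delivered as the nucleophilic carbon of an allylsilane tethered through C3 and C4 to C4a, leaving on C2 a vinyl group that is a masked C2a, distinct from the protected C3a. A check of precursor 19 and product 21 against the target shows that their descriptors map correctly onto (1S,2R,3R); two points need tightening: C3 must be (R), which requires the (R)-configured oxazolidinone auxiliary, and the allylsilane must be geometrically pure E.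

## Logic of the disconnections

26 to 25. The three benzyl–oxygen bonds (two phenolic, one at C3a) are cut last. One hydrogenolysis frees all three hydroxyls without acid or base, which the sulfate tolerates as its salt. The gain is that every earlier intermediate is neutral, lipophilic and free of phenols. The forward step must cleave an aliphatic benzyl ether in the presence of a sulfate ester and must never turn acidic.

25 to 24. The O–S bond at C2a is cut. In 24 the C2a hydroxyl is the only free hydroxyl, so sulfation needs no selectivity. The forward step only has to be driven to completion on a hindered primary alcohol.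

24 to 21. The C2a carbinol is traced back to the vinyl group on C2: the C=C bond is cleaved and the resulting aldehyde reduced. This is what makes C2a different from C3a by construction. The forward step must cleave an alkene next to two electron-rich arenes and must not epimerise C2 at the aldehyde stage; the trans,trans arrangement is the thermodynamically preferred one, which helps.

21 to 19. The C1–C2 bond of ring B is cut, giving a benzhydrol with an (E)-allylsilane side chain. This removes ring B and two of the three stereocentres in one operation and leaves C3 as the only centre to be made beforehand. The forward step must ionise C1 without destroying the allylsilane and must transmit the C3 configuration to C2 and C1; this requires geometric purity of the alkene, because a Z alkene would push the closure toward the 2,3-cis isomer.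

19 to 16 and 17. The C1–C8a bond is cut to an aryl bromide and an aromatic aldehyde. The two aromatic rings are thus joined convergently at the last moment before the key step. The forward step needs a clean bromine–lithium exchange in the presence of the allylsilane and two benzyl ethers; the configuration of the new carbinol is irrelevant.

16 to 15 to 14. The benzyl–oxygen bond at C3a and then the acyl–nitrogen bond to the auxiliary are cut, so C3a goes back to the imide carbonyl. The forward steps are a hydride cleavage that must not epimerise the doubly activated C3 centre, and a simple etherification.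

14 to 12 and 4. The C3–C4 bond is cut, an auxiliary-controlled alkylation of a dienolate by a benzylic bromide. This sets the single stereocentre that controls all others. The forward step must alkylate at the α-carbon, not at the γ-carbon, keep the E alkene out of conjugation, and use the (R)-auxiliary to obtain (R) at C3.

12 to 8 and 9; 8 to 6 and 7; 6 to 5. The acyl–nitrogen bond is cut, then the C2=C3/C2–C3 unit of the acid (the future C3–C2 bond of the target) is traced to a deconjugative condensation of an aldehyde with a two-carbon diacid, and the aldehyde to the alcohol. The reason for this choice over an olefin metathesis is the E geometry, which is fixed here under thermodynamic control in cheap material.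

4 to 3 to 2 to 1. The benzylic C–Br bond, the carbinol oxidation state and the phenolic benzyl ether are removed in turn, reaching a commercial bromophenol aldehyde that already has the full ring A substitution pattern, with bromine at the future C8a.

## Other disconnections considered

Alternative 1: The cut is C4–C4a. In the forward sense the ring A phenol of the acyclic phenol acrylate A1 is deprotonated with Cs2CO3, and the carbon para to the phenolate oxygen (C4a) adds to the acrylate CH2 (C4) in a 6-endo-trig conjugate addition; rearomatisation and protonation of the ester enolate at C3 would give the tetralin ester A2.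
- In its favour: only a mild base is needed (no Lewis acid, no organolithium, no osmium). C3 is set under thermodynamic control next to an epimerisable ester, which is at least the equal of the chosen plan for that centre. The ring A phenol is used as the activating group and emerges free, so one benzyl group fewer is needed; on protecting-group economy at ring A this is better than the chosen plan.
- Against it here: carbon alkylation of a phenolate by a 2-substituted, otherwise unactivated acrylate is weakly precedented and likely slow. The second ortho position of the carbon that carries C1 (ortho to the phenolate oxygen) can close a regioisomeric six-membered ring. The closure creates only C3, so C1 and C2 must already be set as contiguous acyclic stereocentres in A1. After the closure the C3 ester must be reduced, the C3a hydroxyl and the phenol protected, and the C2a silyl ether removed before sulfation: about five operations against three.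
- Comparison: on structure both plans distinguish C2a from C3a by construction (equal). On mechanism the chosen closure is irreversible and forms two stereocentres, whereas A2 would arise from a reversible Michael addition that forms one. On step economy the chosen plan should be shorter overall.

Alternative 2: The cuts are C1–C2 and C3–C4. Irradiation at about 365 nm of the 2-benzylbenzaldehyde A3 would give, by 1,5-hydrogen transfer, a hydroxy-ortho-quinodimethane, which adds dimethyl fumarate A4 in a [4+2] cycloaddition to give the hydroxy diester A5.
- In its favour: it is the most convergent of the four plans. Two C–C bonds, ring B and four stereocentres form in one step from an achiral aldehyde and a commodity dienophile, and the trans C2/C3 relationship follows from the geometry of A4. In bond and step economy up to the tetralin core it is better than the chosen plan.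
- Against it here: A5 is racemic unless a chiral auxiliary on the dienophile or a chiral Lewis acid is added, whereas the chosen plan takes its absolute configuration from a recoverable auxiliary. The two ester groups of A5 are nearly equivalent, while the target needs C2a sulfated and C3a free. The C4 hydroxyl is cis to the C3 ester (only a four-membered lactone would be possible) and trans to the C2 ester, so lactonisation does not readily tell the arms apart. The C4 hydroxyl must also be removed, although this could be merged with the final hydrogenolysis (equal).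
- Comparison: on structure A5 contains all skeletal carbons at once but with the wrong symmetry for this target, whereas 21 has the two arms distinct. On mechanism a concerted cycloaddition and a stepwise cation capture are both credible for the trans,trans triad. On step economy the alternative is better for the core and probably worse once enantiocontrol and arm differentiation are added.

Alternative 3: The cuts are C3–C4 and C4–C4a. Sc(OTf)3 would activate the carbonyl of the trans-3-aryl-2-(silyloxymethyl)indan-1-one A6; trimethylsilyldiazomethane A7 adds to it, and the ring A carbon migrates to the diazo carbon with loss of N2, expanding the five-membered ring to the β-tetralone A8.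
- In its favour: aryl migration is the usual preference in this homologation, so the regiochemistry should be dependable. C2a is already present as a silyl ether while C3a is still absent, so the arms are distinguished by construction (equal to the chosen plan). The 1,2-trans relationship can be secured by equilibration in A6.
- Against it here: the ring expansion creates no stereocentre. A8 is a β-tetralone whose C2 centre is α to the ketone and β to a silyloxy group, so epimerisation, β-elimination and enolisation toward C4 with air oxidation are all possible. C3a is still missing and must be added by a one-carbon homologation of the ketone with control at C3. Enantioenriched A6 needs its own asymmetric synthesis, and A7 is toxic.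
- Comparison: on structure A8 has the right carbon count in ring B but lacks C3a, whereas 21 has every carbon of the target. On mechanism both rely on a cationic rearrangement or capture with good precedent. On step economy the chosen plan forms ring B with two stereocentres and needs three further steps, whereas this alternative needs the expansion plus at least three or four steps to install C3a stereoselectively.

Key step: step 11

Assumption: the sulfate monoesters 25 and 26 are handled and isolated as their sodium salts; they are named and drawn in the hydrogen sulfate form, which is the form in which the target is written.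

## Route

Step 1
Reactants: 1 6-bromovanillin (2-bromo-4-hydroxy-5-methoxybenzaldehyde)
Product: 2 4-(benzyloxy)-2-bromo-5-methoxybenzaldehyde
Conditions: BnBr, K2CO3, DMF, rt
Reagents that add atoms: benzyl bromide, BrCc1ccccc1
Why: Williamson ether synthesis; the phenol para to the aldehyde is acidic and its phenoxide is alkylated cleanly at oxygen.

Step 2
Reactants: 2 4-(benzyloxy)-2-bromo-5-methoxybenzaldehyde
Product: 3 [4-(benzyloxy)-2-bromo-5-methoxyphenyl]methanol
Conditions: NaBH4, MeOH/THF, 0 °C
Reagents that add atoms: none
Why: Borohydride reduction of an aromatic aldehyde; the aryl bromide and the benzyl ether are inert.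

Step 3
Reactants: 3 [4-(benzyloxy)-2-bromo-5-methoxyphenyl]methanol
Product: 4 1-(benzyloxy)-5-bromo-4-(bromomethyl)-2-methoxybenzene
Conditions: PBr3, CH2Cl2, 0 °C
Reagents that add atoms: phosphorus tribromide, BrP(Br)Br
Why: Conversion of an electron-rich benzylic alcohol into the bromide through its phosphite ester; the bromide is reactive and is used soon after preparation.

Step 4
Reactants: 5 3-(trimethylsilyl)propan-1-ol
Product: 6 3-(trimethylsilyl)propanal
Conditions: TEMPO (cat.), PhI(OAc)2, CH2Cl2, rt
Reagents that add atoms: none
Why: Oxoammonium (TEMPO) oxidation of a primary alcohol stops at the aldehyde; the C–Si bond is a spectator.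

Step 5
Reactants: 6 3-(trimethylsilyl)propanal; 7 malonic acid
Product: 8 (3E)-5-(trimethylsilyl)pent-3-enoic acid
Conditions: Et3N, neat, 90 °C; cold aq citric acid work-up
Reagents that add atoms: none
Why: Deconjugative (modified) Knoevenagel–Doebner condensation: the alkylidene malonic acid isomerises to its β,γ-unsaturated form before decarboxylation, which should give the (E)-alk-3-enoic acid. The E geometry of the allylsilane is set here under thermodynamic control.

Step 6
Reactants: 8 (3E)-5-(trimethylsilyl)pent-3-enoic acid; 9 (4R)-4-benzyl-1,3-oxazolidin-2-one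
Product: 12 (4R)-4-benzyl-3-[(3E)-5-(trimethylsilyl)pent-3-enoyl]-1,3-oxazolidin-2-one, via mixed pivalic anhydride 10 (not isolated), via lithium oxazolidinide 11 (not isolated)
Conditions: PivCl, Et3N, THF, −78 to 0 °C; then 11 (from 9, n-BuLi, THF, −78 °C), −78 to 0 °C
Reagents that add atoms: pivaloyl chloride, CC(C)(C)C(Cl)=O (its acyl group is carried only by intermediate 10); n-butyllithium, [Li]CCCC (its lithium is carried only by intermediate 11)
Why: N-acylation of the lithiated oxazolidinone by a mixed pivalic anhydride, which reacts at the less hindered carbonyl; the low temperature and the absence of free amine at the imide stage keep the β,γ-alkene out of conjugation.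

Step 7
Reactants: 12 (4R)-4-benzyl-3-[(3E)-5-(trimethylsilyl)pent-3-enoyl]-1,3-oxazolidin-2-one; 4 1-(benzyloxy)-5-bromo-4-(bromomethyl)-2-methoxybenzene
Product: 14 (4R)-4-benzyl-3-[(2R,3E)-2-{[4-(benzyloxy)-2-bromo-5-methoxyphenyl]methyl}-5-(trimethylsilyl)pent-3-enoyl]-1,3-oxazolidin-2-one, via sodium dienolate 13 (not isolated)
Conditions: NaN(SiMe3)2 (1.0 equiv), THF, −78 °C; then 4, −78 to −45 °C; AcOH quench at −78 °C
Reagents that add atoms: sodium bis(trimethylsilyl)amide, [Na+].C[Si](C)(C)[N-][Si](C)(C)C (its sodium is carried only by intermediate 13)
Why: Evans asymmetric alkylation: the sodium-chelated (Z)-dienolate reacts with the benzylic bromide at its α-carbon, the kinetic site of such dienolates, on the face opposite the C4 benzyl group of the (R)-auxiliary. This gives the (2R) centre, the future C3. A slight deficit of base and a cold acidic quench protect the doubly activated α-centre from epimerisation and the alkene from migration.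

Step 8
Reactants: 14 (4R)-4-benzyl-3-[(2R,3E)-2-{[4-(benzyloxy)-2-bromo-5-methoxyphenyl]methyl}-5-(trimethylsilyl)pent-3-enoyl]-1,3-oxazolidin-2-one
Product: 15 (2R,3E)-2-{[4-(benzyloxy)-2-bromo-5-methoxyphenyl]methyl}-5-(trimethylsilyl)pent-3-en-1-ol
Conditions: LiBH4, MeOH (1 equiv), Et2O, 0 °C
Reagents that add atoms: none
Why: Reductive cleavage of the N-acyl oxazolidinone at the exocyclic carbonyl gives the primary alcohol and releases the auxiliary for recovery; the non-basic hydride conditions should not epimerise the stereocentre.

Step 9
Reactants: 15 (2R,3E)-2-{[4-(benzyloxy)-2-bromo-5-methoxyphenyl]methyl}-5-(trimethylsilyl)pent-3-en-1-ol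
Product: 16 [(2E,4R)-5-[4-(benzyloxy)-2-bromo-5-methoxyphenyl]-4-[(benzyloxy)methyl]pent-2-en-1-yl]trimethylsilane
Conditions: NaH, BnBr, Bu4NI (cat.), THF/DMF, 0 °C to rt
Reagents that add atoms: benzyl bromide, BrCc1ccccc1
Why: Williamson etherification of the primary alkoxide; the allylsilane and the aryl bromide do not react with NaH, and the stereocentre carries no acidic hydrogen.

Step 10
Reactants: 16 [(2E,4R)-5-[4-(benzyloxy)-2-bromo-5-methoxyphenyl]-4-[(benzyloxy)methyl]pent-2-en-1-yl]trimethylsilane; 17 4-(benzyloxy)-3-methoxybenzaldehyde
Product: 19 [5-(benzyloxy)-2-{(2R,3E)-2-[(benzyloxy)methyl]-5-(trimethylsilyl)pent-3-en-1-yl}-4-methoxyphenyl][4-(benzyloxy)-3-methoxyphenyl]methanol (both carbinol epimers), via aryllithium 18 (not isolated)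
Conditions: n-BuLi, THF, −78 °C; then 17, −78 °C; pH 7 buffer
Reagents that add atoms: n-butyllithium, [Li]CCCC (its lithium is carried only by intermediate 18)
Why: Bromine–lithium exchange followed by 1,2-addition of the aryllithium to the aldehyde forms the C1–C8a bond. The carbinol centre forms without control, which does not matter because both epimers ionise to the same cation. The acid-labile benzhydrol is passed quickly through base-washed silica and used at once.

Step 11
Reactants: 19 [5-(benzyloxy)-2-{(2R,3E)-2-[(benzyloxy)methyl]-5-(trimethylsilyl)pent-3-en-1-yl}-4-methoxyphenyl][4-(benzyloxy)-3-methoxyphenyl]methanol (both carbinol epimers)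
Product: 21 (1S,2R,3R)-7-(benzyloxy)-1-[4-(benzyloxy)-3-methoxyphenyl]-3-[(benzyloxy)methyl]-2-ethenyl-6-methoxy-1,2,3,4-tetrahydronaphthalene, via benzhydryl cation 20 (not isolated)
Conditions: BF3·OEt2 (1.2 equiv), 2,6-di-tert-butyl-4-methylpyridine (0.2 equiv), CH2Cl2 (0.01 M), −78 °C
Reagents that add atoms: none
Why: BF3·OEt2 complexes the carbinol oxygen of either epimer of 19 and ionises it to the same benzhydryl cation 20, stabilised by the C6 methoxy group of ring A (para to C8a) and by the 4-benzyloxy group of ring C. The (E)-allylsilane attacks C1 through the alkene carbon remote from silicon (the carbon bonded to C3, the future C2), the charge developing on the neighbouring carbon is stabilised by the β C–Si bond, and loss of the silyl group to fluoride leaves the vinyl group; this is an intramolecular Hosomi–Sakurai allylation of a diarylmethyl cation, a known cation–allylsilane cyclisation. Ring B closes in the 6-exo-trig mode with respect to the allylsilane alkene (only the attacking carbon enters the ring), through a chair-like array of C1, C2, C3, C4, C4a and C8a. C2 is controlled by the preset C3 centre: with the C3 benzyloxymethyl arm pseudo-equatorial, the E alkene lies equatorial without A(1,3) strain and presents the face that puts the future vinyl group trans to the C3 arm (2R). C1 is controlled by the same chair: the planar cation should be attacked on the face that leaves ring C pseudo-equatorial and anti to the vinyl group (1S), so the trans,trans triad should predominate, with the C1 epimer as the most likely minor isomer. The step needs carbon attack to outrun protodesilylation and capture of the cation by the C3a ether oxygen; low temperature, high dilution and the hindered base secure this, together with the irreversibility of desilylation (oxygen capture through a seven-membered oxonium ion is reversible). Attack through the other alkene carbon is excluded because it would form a seven-membered ring and a cation without β-silicon stabilisation.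

Step 12
Reactants: 21 (1S,2R,3R)-7-(benzyloxy)-1-[4-(benzyloxy)-3-methoxyphenyl]-3-[(benzyloxy)methyl]-2-ethenyl-6-methoxy-1,2,3,4-tetrahydronaphthalene
Product: 24 [(1S,2R,3R)-7-(benzyloxy)-1-[4-(benzyloxy)-3-methoxyphenyl]-3-[(benzyloxy)methyl]-6-methoxy-1,2,3,4-tetrahydronaphthalen-2-yl]methanol, via vicinal diol 22 (not isolated), via aldehyde 23 (not isolated)
Conditions: OsO4 (2 mol %), NaIO4, 2,6-lutidine, dioxane/H2O, rt; filter; then NaBH4, MeOH, 0 °C
Reagents that add atoms: osmium tetroxide, O=[Os](=O)(=O)=O (delivers the oxygen atoms of diol 22, one of which remains as the C2a oxygen); sodium periodate, [Na+].[O-]I(=O)(=O)=O (terminal oxidant that replenishes them)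
Why: Lemieux–Johnson cleavage of the only alkene gives aldehyde 23, which is reduced in the same flask by NaBH4. The buffered conditions leave the electron-rich arenes and benzyl ethers alone, and the C2 centre of the aldehyde already has the thermodynamically preferred trans,trans arrangement.

Step 13
Reactants: 24 [(1S,2R,3R)-7-(benzyloxy)-1-[4-(benzyloxy)-3-methoxyphenyl]-3-[(benzyloxy)methyl]-6-methoxy-1,2,3,4-tetrahydronaphthalen-2-yl]methanol
Product: 25 [(1S,2R,3R)-7-(benzyloxy)-1-[4-(benzyloxy)-3-methoxyphenyl]-3-[(benzyloxy)methyl]-6-methoxy-1,2,3,4-tetrahydronaphthalen-2-yl]methyl hydrogen sulfate (handled as the sodium salt)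
Conditions: SO3·pyridine, pyridine, rt; then aq NaHCO3
Reagents that add atoms: sulfur trioxide–pyridine complex, [O-]S(=O)(=O)[n+]1ccccc1
Why: O-Sulfonation of the only free hydroxyl with a mild SO3 donor; the bicarbonate work-up exchanges pyridinium for sodium, which protects the monoester from acid and avoids a catalyst poison in the next step.

Step 14
Reactants: 25 [(1S,2R,3R)-7-(benzyloxy)-1-[4-(benzyloxy)-3-methoxyphenyl]-3-[(benzyloxy)methyl]-6-methoxy-1,2,3,4-tetrahydronaphthalen-2-yl]methyl hydrogen sulfate (sodium salt)
Product: 26 [(1S,2R,3R)-7-hydroxy-1-(4-hydroxy-3-methoxyphenyl)-3-(hydroxymethyl)-6-methoxy-1,2,3,4-tetrahydronaphthalen-2-yl]methyl hydrogen sulfate (CNP0184747.1, isolated as the sodium salt)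
Conditions: H2 (1 atm), 10% Pd/C, MeOH/H2O, rt
Reagents that add atoms: none
Why: Catalytic hydrogenolysis removes the two aryl benzyl ethers and the alkyl benzyl ether under neutral conditions; sulfate monoester salts are inert to Pd/C and hydrogen, and no stereocentre is touched.

## Compound list

1 | 6-bromovanillin (2-bromo-4-hydroxy-5-methoxybenzaldehyde) | O=Cc1cc(OC)c(O)cc1Br | starting material
2 | 4-(benzyloxy)-2-bromo-5-methoxybenzaldehyde | O=Cc1cc(OC)c(OCc2ccccc2)cc1Br | intermediate
3 | [4-(benzyloxy)-2-bromo-5-methoxyphenyl]methanol | OCc1cc(OC)c(OCc2ccccc2)cc1Br | intermediate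
4 | 1-(benzyloxy)-5-bromo-4-(bromomethyl)-2-methoxybenzene | BrCc1cc(OC)c(OCc2ccccc2)cc1Br | intermediate
5 | 3-(trimethylsilyl)propan-1-ol | C[Si](C)(C)CCCO | starting material
6 | 3-(trimethylsilyl)propanal | C[Si](C)(C)CCC=O | intermediate
7 | malonic acid | OC(=O)CC(=O)O | starting material
8 | (3E)-5-(trimethylsilyl)pent-3-enoic acid | C[Si](C)(C)C/C=C/CC(=O)O | intermediate
9 | (4R)-4-benzyl-1,3-oxazolidin-2-one | O=C1N[C@H](Cc2ccccc2)CO1 | starting material
10 | (3E)-5-(trimethylsilyl)pent-3-enoic pivalic anhydride | C[Si](C)(C)C/C=C/CC(=O)OC(=O)C(C)(C)C | intermediate (not isolated)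
11 | lithium (4R)-4-benzyl-2-oxo-1,3-oxazolidin-3-ide | [Li+].O=C1[N-][C@H](Cc2ccccc2)CO1 | intermediate (not isolated)
12 | (4R)-4-benzyl-3-[(3E)-5-(trimethylsilyl)pent-3-enoyl]-1,3-oxazolidin-2-one | C[Si](C)(C)C/C=C/CC(=O)N1[C@H](Cc2ccccc2)COC1=O | intermediate
13 | sodium (1Z,3E)-1-[(4R)-4-benzyl-2-oxo-1,3-oxazolidin-3-yl]-5-(trimethylsilyl)penta-1,3-dien-1-olate | C[Si](C)(C)C/C=C/C=C(\[O-])N1[C@H](Cc2ccccc2)COC1=O.[Na+] | intermediate (not isolated)
14 | (4R)-4-benzyl-3-[(2R,3E)-2-{[4-(benzyloxy)-2-bromo-5-methoxyphenyl]methyl}-5-(trimethylsilyl)pent-3-enoyl]-1,3-oxazolidin-2-one | COc1cc(C[C@@H](C(=O)N2[C@H](Cc3ccccc3)COC2=O)/C=C/C[Si](C)(C)C)c(Br)cc1OCc1ccccc1 | intermediate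
15 | (2R,3E)-2-{[4-(benzyloxy)-2-bromo-5-methoxyphenyl]methyl}-5-(trimethylsilyl)pent-3-en-1-ol | COc1cc(C[C@@H](CO)/C=C/C[Si](C)(C)C)c(Br)cc1OCc1ccccc1 | intermediate
16 | [(2E,4R)-5-[4-(benzyloxy)-2-bromo-5-methoxyphenyl]-4-[(benzyloxy)methyl]pent-2-en-1-yl]trimethylsilane | COc1cc(C[C@@H](COCc2ccccc2)/C=C/C[Si](C)(C)C)c(Br)cc1OCc1ccccc1 | intermediate
17 | 4-(benzyloxy)-3-methoxybenzaldehyde | COc1cc(C=O)ccc1OCc1ccccc1 | starting material
18 | {5-(benzyloxy)-2-[(2R,3E)-2-[(benzyloxy)methyl]-5-(trimethylsilyl)pent-3-en-1-yl]-4-methoxyphenyl}lithium | COc1cc(C[C@@H](COCc2ccccc2)/C=C/C[Si](C)(C)C)c([Li])cc1OCc1ccccc1 | intermediate (not isolated)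
19 | [5-(benzyloxy)-2-{(2R,3E)-2-[(benzyloxy)methyl]-5-(trimethylsilyl)pent-3-en-1-yl}-4-methoxyphenyl][4-(benzyloxy)-3-methoxyphenyl]methanol (both carbinol epimers) | COc1cc(C(O)c2cc(OCc3ccccc3)c(OC)cc2C[C@@H](COCc2ccccc2)/C=C/C[Si](C)(C)C)ccc1OCc1ccccc1 | intermediate
20 | diarylmethyl (benzhydryl) cation derived from 19 by loss of hydroxide | COc1cc([CH+]c2cc(OCc3ccccc3)c(OC)cc2C[C@@H](COCc2ccccc2)/C=C/C[Si](C)(C)C)ccc1OCc1ccccc1 | intermediate (not isolated)
21 | (1S,2R,3R)-7-(benzyloxy)-1-[4-(benzyloxy)-3-methoxyphenyl]-3-[(benzyloxy)methyl]-2-ethenyl-6-methoxy-1,2,3,4-tetrahydronaphthalene | COc1cc([C@H]2c3cc(OCc4ccccc4)c(OC)cc3C[C@@H](COCc3ccccc3)[C@@H]2C=C)ccc1OCc1ccccc1 | intermediate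
22 | 1-[(1S,2R,3R)-7-(benzyloxy)-1-[4-(benzyloxy)-3-methoxyphenyl]-3-[(benzyloxy)methyl]-6-methoxy-1,2,3,4-tetrahydronaphthalen-2-yl]ethane-1,2-diol (both carbinol epimers) | COc1cc([C@H]2c3cc(OCc4ccccc4)c(OC)cc3C[C@@H](COCc3ccccc3)[C@@H]2C(O)CO)ccc1OCc1ccccc1 | intermediate (not isolated)
23 | (1S,2R,3R)-7-(benzyloxy)-1-[4-(benzyloxy)-3-methoxyphenyl]-3-[(benzyloxy)methyl]-6-methoxy-1,2,3,4-tetrahydronaphthalene-2-carbaldehyde | COc1cc([C@H]2c3cc(OCc4ccccc4)c(OC)cc3C[C@@H](COCc3ccccc3)[C@@H]2C=O)ccc1OCc1ccccc1 | intermediate (not isolated)
24 | [(1S,2R,3R)-7-(benzyloxy)-1-[4-(benzyloxy)-3-methoxyphenyl]-3-[(benzyloxy)methyl]-6-methoxy-1,2,3,4-tetrahydronaphthalen-2-yl]methanol | COc1cc([C@H]2c3cc(OCc4ccccc4)c(OC)cc3C[C@@H](COCc3ccccc3)[C@@H]2CO)ccc1OCc1ccccc1 | intermediate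
25 | [(1S,2R,3R)-7-(benzyloxy)-1-[4-(benzyloxy)-3-methoxyphenyl]-3-[(benzyloxy)methyl]-6-methoxy-1,2,3,4-tetrahydronaphthalen-2-yl]methyl hydrogen sulfate | COc1cc([C@H]2c3cc(OCc4ccccc4)c(OC)cc3C[C@@H](COCc3ccccc3)[C@@H]2COS(=O)(=O)O)ccc1OCc1ccccc1 | intermediate
26 | [(1S,2R,3R)-7-hydroxy-1-(4-hydroxy-3-methoxyphenyl)-3-(hydroxymethyl)-6-methoxy-1,2,3,4-tetrahydronaphthalen-2-yl]methyl hydrogen sulfate | COc1cc([C@H]2c3cc(O)c(OC)cc3C[C@@H](CO)[C@@H]2COS(=O)(=O)O)ccc1O | target

## Step count and least certain steps

Total step count: 14. Longest linear sequence: 11 steps (from 1 through steps 1 to 3 and 7 to 14; the branch from 5 through steps 4 to 6 and 7 to 14 is equally long).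

Step 11 (key step). What is most likely to go wrong is poor facial selectivity at C1, because a pseudo-equatorial ring C suffers peri strain with the C8 hydrogen, or protodesilylation of the allylsilane by the protic species released when the carbinol is ionised, before ring closure can occur. The fallback sets out from 16 and returns at 21; it replaces the cation by a neutral para-quinone methide that is activated by a catalytic acid only. Aryllithium 18, made from 16 as in step 10, is added to commercial 4-[(tert-butyldimethylsilyl)oxy]-3-methoxybenzaldehyde to give the silyl-protected carbinol F1. K2CO3 in MeOH removes the aryl silyl ether selectively and gives the para-hydroxybenzhydrol F2. A catalytic Brønsted acid (diphenyl phosphate, CH2Cl2, 0 °C) dehydrates F2 to the para-quinone methide F3, which is not isolated; the allylsilane adds to it in a 1,6-conjugate sense through the same chair and gives the cyclised phenol F4. Benzylation of F4 (BnBr, K2CO3, DMF) returns to 21. Acid-catalysed formation of para-quinone methides from para-hydroxybenzyl alcohols and 1,6-addition of allylsilanes to them are both known reaction types.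

Step 5. What is most likely to go wrong is incomplete deconjugation, which would leave the α,β-unsaturated acid in the product, or partial protodesilylation of the allylsilane in the hot, weakly acidic melt. The fallback sets out from 11 and 4 and returns at 14; it introduces the silyl group by olefin metathesis after the stereocentre is set. Lithium salt 11 is acylated with commercial but-3-enoyl chloride to the imide F5. The sodium dienolate of F5 is alkylated with 4 as in step 7 to give the α-vinyl imide F6. Cross-metathesis of F6 with an excess of allyltrimethylsilane (second-generation Grubbs catalyst RuCl2(=CHPh)(H2IMes)(PCy3), CH2Cl2, 40 °C) gives 14; the branched allylic carbon should favour the E alkene, though less strictly than step 5 does.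

Step 7. What is most likely to go wrong is loss of regio- or stereochemical integrity of the dienolate: alkylation at the γ-carbon, migration of the alkene into conjugation, or epimerisation of the doubly activated α-centre by excess base. The fallback sets out from 9 and 4 and returns at 15; it avoids a dienolate by masking the alkene as a selenide. γ-Butyrolactone is opened with sodium benzeneselenolate (from PhSeSePh and NaBH4, DMF, 120 °C) to 4-(phenylselanyl)butanoic acid F7. Coupling of F7 with 9 (DCC, cat. DMAP, CH2Cl2) gives the imide F8. The ordinary sodium enolate of F8 is alkylated with 4 under the same facial control to give the selenide imide F9. LiBH4 cleaves the auxiliary and gives the selenide alcohol F10. Oxidation with H2O2 and syn-elimination of the selenoxide unmask the vinyl alcohol F11. Cross-metathesis of F11 with allyltrimethylsilane under the conditions named above gives 15.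

Step 14. What is most likely to go wrong is loss of the sulfate by acid-promoted solvolysis if the medium turns acidic, or stalling of the hydrogenolysis at the aliphatic benzyl ether because the amphiphilic salt 25 is hard to purify and carries catalyst poisons from step 13. The fallback sets out from 24 and returns at 26; it carries the sulfate as a neutral, chromatographable diester. Alcohol 24 is treated with 2,2,2-trichloroethoxysulfuryl-2-methylimidazolium triflate and 1-methylimidazole in THF to give the trichloroethyl-protected sulfate F12, which is purified on silica. Catalytic transfer hydrogenolysis (Pd/C, HCO2NH4, MeOH) then removes the three benzyl ethers and, by reductive fragmentation, the trichloroethyl group in one buffered operation, giving 26 as its ammonium salt.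

## Further compounds

F1 | step 11 | [5-(benzyloxy)-2-{(2R,3E)-2-[(benzyloxy)methyl]-5-(trimethylsilyl)pent-3-en-1-yl}-4-methoxyphenyl]{4-[(tert-butyldimethylsilyl)oxy]-3-methoxyphenyl}methanol (both carbinol epimers) | COc1cc(C(O)c2cc(OCc3ccccc3)c(OC)cc2C[C@@H](COCc2ccccc2)/C=C/C[Si](C)(C)C)ccc1O[Si](C)(C)C(C)(C)C
F2 | step 11 | 4-{[5-(benzyloxy)-2-{(2R,3E)-2-[(benzyloxy)methyl]-5-(trimethylsilyl)pent-3-en-1-yl}-4-methoxyphenyl](hydroxy)methyl}-2-methoxyphenol (both carbinol epimers) | COc1cc(C(O)c2cc(OCc3ccccc3)c(OC)cc2C[C@@H](COCc2ccccc2)/C=C/C[Si](C)(C)C)ccc1O
F3 | step 11 | 4-{[5-(benzyloxy)-2-{(2R,3E)-2-[(benzyloxy)methyl]-5-(trimethylsilyl)pent-3-en-1-yl}-4-methoxyphenyl]methylidene}-2-methoxycyclohexa-2,5-dien-1-one (para-quinone methide, not isolated) | COC1=CC(=Cc2cc(OCc3ccccc3)c(OC)cc2C[C@@H](COCc2ccccc2)/C=C/C[Si](C)(C)C)C=CC1=O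
F4 | step 11 | 4-[(1S,2R,3R)-7-(benzyloxy)-3-[(benzyloxy)methyl]-2-ethenyl-6-methoxy-1,2,3,4-tetrahydronaphthalen-1-yl]-2-methoxyphenol | COc1cc([C@H]2c3cc(OCc4ccccc4)c(OC)cc3C[C@@H](COCc3ccccc3)[C@@H]2C=C)ccc1O
F5 | step 5 | (4R)-4-benzyl-3-(but-3-enoyl)-1,3-oxazolidin-2-one | C=CCC(=O)N1[C@H](Cc2ccccc2)COC1=O
F6 | step 5 | (4R)-4-benzyl-3-[(2R)-2-{[4-(benzyloxy)-2-bromo-5-methoxyphenyl]methyl}but-3-enoyl]-1,3-oxazolidin-2-one | COc1cc(C[C@@H](C(=O)N2[C@H](Cc3ccccc3)COC2=O)C=C)c(Br)cc1OCc1ccccc1
F7 | step 7 | 4-(phenylselanyl)butanoic acid | OC(=O)CCC[Se]c1ccccc1
F8 | step 7 | (4R)-4-benzyl-3-[4-(phenylselanyl)butanoyl]-1,3-oxazolidin-2-one | O=C(CCC[Se]c1ccccc1)N1[C@H](Cc2ccccc2)COC1=O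
F9 | step 7 | (4R)-4-benzyl-3-[(2R)-2-{[4-(benzyloxy)-2-bromo-5-methoxyphenyl]methyl}-4-(phenylselanyl)butanoyl]-1,3-oxazolidin-2-one | COc1cc(C[C@@H](C(=O)N2[C@H](Cc3ccccc3)COC2=O)CC[Se]c2ccccc2)c(Br)cc1OCc1ccccc1
F10 | step 7 | (2R)-2-{[4-(benzyloxy)-2-bromo-5-methoxyphenyl]methyl}-4-(phenylselanyl)butan-1-ol | COc1cc(C[C@@H](CO)CC[Se]c2ccccc2)c(Br)cc1OCc1ccccc1
F11 | step 7 | (2R)-2-{[4-(benzyloxy)-2-bromo-5-methoxyphenyl]methyl}but-3-en-1-ol | COc1cc(C[C@@H](CO)C=C)c(Br)cc1OCc1ccccc1
F12 | step 14 | [(1S,2R,3R)-7-(benzyloxy)-1-[4-(benzyloxy)-3-methoxyphenyl]-3-[(benzyloxy)methyl]-6-methoxy-1,2,3,4-tetrahydronaphthalen-2-yl]methyl 2,2,2-trichloroethyl sulfate | COc1cc([C@H]2c3cc(OCc4ccccc4)c(OC)cc3C[C@@H](COCc3ccccc3)[C@@H]2COS(=O)(=O)OCC(Cl)(Cl)Cl)ccc1OCc1ccccc1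
A1 | alternative 1 | methyl 4-[4-(benzyloxy)-3-methoxyphenyl]-3-{[(tert-butyldimethylsilyl)oxy]methyl}-4-(3-hydroxy-4-methoxyphenyl)-2-methylidenebutanoate (acyclic phenol acrylate) | COc1cc([C@@H](c2cc(O)c(OC)cc2)[C@@H](CO[Si](C)(C)C(C)(C)C)C(=C)C(=O)OC)ccc1OCc1ccccc1
A2 | alternative 1 | methyl trans,trans-1-[4-(benzyloxy)-3-methoxyphenyl]-2-{[(tert-butyldimethylsilyl)oxy]methyl}-7-hydroxy-6-methoxy-1,2,3,4-tetrahydronaphthalene-3-carboxylate | COc1cc([C@H]2c3cc(O)c(OC)cc3C[C@@H](C(=O)OC)[C@@H]2CO[Si](C)(C)C(C)(C)C)ccc1OCc1ccccc1
A3 | alternative 2 | 4-(benzyloxy)-2-{[4-(benzyloxy)-3-methoxyphenyl]methyl}-5-methoxybenzaldehyde | COc1cc(Cc2cc(OCc3ccccc3)c(OC)cc2C=O)ccc1OCc1ccccc1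
A4 | alternative 2 | dimethyl fumarate | COC(=O)/C=C/C(=O)OC
A5 | alternative 2 | dimethyl 7-(benzyloxy)-1-[4-(benzyloxy)-3-methoxyphenyl]-4-hydroxy-6-methoxy-1,2,3,4-tetrahydronaphthalene-2,3-dicarboxylate (trans,trans at C1 to C3, C4 hydroxyl cis to the C3 ester) | COc1cc([C@H]2c3cc(OCc4ccccc4)c(OC)cc3[C@@H](O)[C@@H](C(=O)OC)[C@@H]2C(=O)OC)ccc1OCc1ccccc1
A6 | alternative 3 | trans-5-(benzyloxy)-3-[4-(benzyloxy)-3-methoxyphenyl]-2-{[(tert-butyldimethylsilyl)oxy]methyl}-6-methoxy-2,3-dihydro-1H-inden-1-one | COc1cc([C@H]2c3cc(OCc4ccccc4)c(OC)cc3C(=O)[C@@H]2CO[Si](C)(C)C(C)(C)C)ccc1OCc1ccccc1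
A7 | alternative 3 | trimethylsilyldiazomethane | C[Si](C)(C)C=[N+]=[N-]
A8 | alternative 3 | trans-7-(benzyloxy)-1-[4-(benzyloxy)-3-methoxyphenyl]-2-{[(tert-butyldimethylsilyl)oxy]methyl}-6-methoxy-1,4-dihydronaphthalen-3(2H)-one | COc1cc([C@H]2c3cc(OCc4ccccc4)c(OC)cc3CC(=O)[C@@H]2CO[Si](C)(C)C(C)(C)C)ccc1OCc1ccccc1
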